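**Analysis of the target**

Compound 16 (C18H10O8) is a bis-coumarin: two 2H-chromen-2-one units joined by one diaryl ether oxygen between C6 of unit A and C5' of unit B. Unit A has a free hydroxyl at C7, next to the ether; unit B has hydroxyls at C6' and C7'. There is no stereocenter and no chain; every carbon is sp2, and the only conformational element is the twist about the ether oxygen. The sensitive groups are the two α-pyranone lactones (opened by hydroxide or alkoxide, Michael acceptors at C4 and C4'), the 6',7'-catechol (easily oxidized in basic, aerobic media) and three acidic phenols. The difficulty lies in ring B: C5', C6' and C7' carry three contiguous oxygens, and the one at C5', wedged between C4a' and C6' and peri to C4'–H, must be the one that bears the aryl group. Arylating a 5'-phenol, or functionalizing C5' of a finished coumarin, would be hindered and regiochemically ambiguous. The strategy rests on the sequence C7'(OH)–C8'(H)–C8a'(O1') in ring B. Read backwards, C8' is the methyl group on C6 of a 2-pyranone (C6 = C8a', C5 = C4a'), C7' is an ester carbon, and C5'=C6' is an enol-ether bridge on pyranone C5 that already holds the aryloxy oxygen and the masked 6'-oxygen.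

**Retrosynthetic reasoning**

16 from 15. The two O–CH3 bonds at O7 and O6' are cut last. Methyl is chosen because both groups arrive with purchasable building blocks (11 and 7) and because Lewis-acid ether cleavage touches neither the diaryl ether nor the lactones. The 7'-hydroxyl needs no protection, since the ring closure delivers it free.

15 from 12. Ring B is opened at C7'–C8'. This is the only ring B bond whose cleavage leaves every oxygen in place: C8' becomes the C6 methyl of a 2-pyranone, C7' a methyl ester, and C5'=C6' remains a fully substituted enol-ether double bond carrying the aryloxy and methoxy groups. Any other cut in ring B would break a C–O bond of the hindered ether or require a late oxygenation of a crowded arene. The gain is that the 5',6',7' pattern and the diaryl ether are fixed on an open chain before the benzene ring exists, and lactone B is already at the coumarin oxidation level. In the forward direction the pyranone methyl must be deprotonated (trienolate 13), its carbon must attack the ester carbonyl, the alkoxy group must leave (dienone 14), and the ring must aromatize to 15, all without a nucleophile opening either lactone.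

12 from 10 and 11. The vinylic C5'–O bond is cut, not the aryl C6–O bond. C5' is the β-carbon of an acrylate and therefore an electrophile for addition–elimination, whereas C6 of 11 is an unactivated, electron-rich arene carbon. The hindered ether is thus made by a phenoxide attacking an sp2 carbon of an open chain. Chloride is the leaving group; a sulfonate ester at this position would offer the phenoxide a competing attack at sulfur, with the stabilized keto-ester enolate as leaving group. The forward step must add the phenoxide of 11 to a tetrasubstituted, donor–acceptor double bond under a base too weak to touch the pyranone methyl.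

10 from 9. The C5'–Cl bond is traced back to the ketone of the α-methoxy-β-keto ester 9 by deoxychlorination through the enol. The geometry of the new double bond need not be controlled, because the ring closure equilibrates it.

9 from 6 and 7. The C5'–C6' bond is cut between the acyl carbon and the ester α-carbon: a crossed Claisen acylation of the enolate 8 of 7 by acid chloride 6. One purchasable piece thereby brings in C6' with its methoxy group and C7' as the ester.

6 from 5 from 4. These are functional-group changes at the carboxyl carbon that becomes C5'. The ester in 4 is tert-butyl because it is removed by acid, which 2-pyranones tolerate; an ester that needs saponification would cost the pyranone ring.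

4 from 1 and 2. The pyranone is cut at O1'–C2' and C4'–C4a', the reverse of a Michael addition of 1 to 2 followed by lactonization of adduct 3. Compound 1 supplies C8' (methyl), C8a' with O1', C4a' and C5'; compound 2 supplies C4', C3' and C2'.

**Alternatives that were turned down**

Alternative 1: Both lactone rings are disconnected at O1–C8a and O1'–C8a' and traced to ketones. The precursor is the diaryl ether bis(1-indanone) A1, and the key step is a double Baeyer–Villiger oxidation with a peracid that inserts oxygen between each carbonyl carbon and its aryl carbon, giving the bis(3,4-dihydrocoumarin) A2.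
- For: the indanone carbonyl is para to the ether position of unit A, so the diaryl ether of A1 can be made by ordinary SNAr. Aryl migration is also favoured in both halves by a para oxygen donor. Each reaction type is well precedented, and on that point this route is stronger than the chosen one.
- Against: A2 is at the wrong oxidation level. C3–C4 and C3'–C4' must each be dehydrogenated, twice on one molecule, under oxidizing conditions that an electron-rich tri-alkoxy diaryl ether tolerates poorly. The peracid itself can hydroxylate the same electron-rich rings. The aryl ester lactones of A2 are more labile than coumarins, and the indanone halves are not commodity chemicals.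
- Comparison: the chosen route offers oxidation-state economy, since the pyranone arrives unsaturated and ring B becomes aromatic in the step that closes it. The price is one unprecedented step.

Alternative 2: Both lactone C–O bonds are again cut at O1–C8a and O1'–C8a', but to aryl C–H bonds. The precursor is the bis-(E)-cinnamic acid A3, and the key step is a double photo-oxidative lactonization (flavin photocatalyst, visible light, air) to the tri-O-methyl ether A4.
- For: this is the shortest route. A3 follows from an SNAr-derived diaryl ether dialdehyde by a double Knoevenagel condensation, and A4 is one deprotection from the target. On step count it clearly beats the chosen route.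
- Against: two C–H oxygenations must both succeed on one substrate, so any inefficiency is squared. Ring A has a second free ortho position. The electron-rich diaryl ether competes for the photo-oxidant, and the coumarin products absorb light and can photodimerize at C3=C4.
- Comparison: the chosen route is longer but places every oxygen through carbonyl chemistry, with no C–H functionalization whose site or efficiency must be trusted.

Alternative 3: Benzene ring A is disconnected at C5–C6 and C4a–C8a. The 4-aryloxy-1,3-bis(silyloxy)diene A5 and methyl propiolate A6 undergo a Diels–Alder reaction, and loss of methanol gives the resorcylate A7.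
- For: regiochemistry is reliable, the 7-hydroxyl comes free, and the hindered ether bond is made earlier by simple O-alkylation of a phenol. That last point it shares with the chosen route.
- Against: the difficult ring B is not solved but pushed into a 5-hydroxy-6,7-dioxygenated coumarin starting material. The diene terminus that must bond carries a bulky aryloxy group. After the cycloaddition, the ester of A7 must be reduced to the aldehyde level and extended by two carbons to build pyranone A, in the presence of lactone B, which competes in any hydride reduction.
- Comparison: the chosen route builds the difficult ring rather than the easy one, and after the key step only ether cleavage remains.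

Key step: step 7

Remark: steps 5 and 6 are not expected to control the geometry of the tetrasubstituted double bond; 10 and 12 are drawn and named as the Z isomers, and mixtures would be carried on because both isomers converge in step 7.

**Route**

Step 1
Reactants: 1 tert-butyl acetoacetate; 2 ethyl propiolate
Product: 4 tert-butyl 6-methyl-2-oxo-2H-pyran-5-carboxylate, via acetylglutaconate diester 3 (not isolated)
Conditions: DBU (cat.), MeCN, 0 °C → 60 °C
Reagents that add atoms: none
Why: Base-catalysed Michael addition of the acetoacetate carbon to the alkynoate gives 3, whose enol oxygen lactonizes onto the ethyl ester with loss of ethanol (the addition–cyclocondensation route to 2-pyranones). The E and Z forms of 3 interconvert through the glutaconate anion, and the tert-butyl ester is too hindered to compete.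

Step 2
Reactants: 4 tert-butyl 6-methyl-2-oxo-2H-pyran-5-carboxylate
Product: 5 6-methyl-2-oxo-2H-pyran-5-carboxylic acid
Conditions: CF3CO2H, CH2Cl2, rt
Reagents that add atoms: none
Why: Acidolysis of a tert-butyl ester through the tert-butyl cation; the 2-pyranone lactone is stable to anhydrous acid.

Step 3
Reactants: 5 6-methyl-2-oxo-2H-pyran-5-carboxylic acid
Product: 6 6-methyl-2-oxo-2H-pyran-5-carbonyl chloride
Conditions: (COCl)2, DMF (cat.), CH2Cl2, 0 °C → rt; used crude
Reagents that add atoms: oxalyl chloride, O=C(Cl)C(=O)Cl
Why: Standard acid chloride formation under chloroiminium catalysis; the conditions are neutral and free of nucleophiles, so the pyranone is untouched.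

Step 4
Reactants: 7 methyl methoxyacetate; 6 6-methyl-2-oxo-2H-pyran-5-carbonyl chloride
Product: 9 methyl 2-methoxy-3-(6-methyl-2-oxo-2H-pyran-5-yl)-3-oxopropanoate (racemic), via lithium ester enolate 8 (not isolated)
Conditions: 7 (2.2 equiv), LiN(SiMe3)2 (2.2 equiv), THF, −78 °C; then 6, −78 °C; AcOH quench
Reagents that add atoms: none
Why: Crossed Claisen acylation of a preformed lithium ester enolate by an acid chloride, which is far more electrophilic than the lactone carbonyl at −78 °C. The second equivalent of enolate converts the product into its stabilized enolate and so stops over-acylation. The new stereocenter at C2 is racemic and is removed in step 5.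

Step 5
Reactants: 9 methyl 2-methoxy-3-(6-methyl-2-oxo-2H-pyran-5-yl)-3-oxopropanoate
Product: 10 methyl (Z)-3-chloro-2-methoxy-3-(6-methyl-2-oxo-2H-pyran-5-yl)prop-2-enoate
Conditions: (COCl)2, DMF (1.5 equiv each), CH2Cl2, 0 °C → 40 °C
Reagents that add atoms: oxalyl chloride, O=C(Cl)C(=O)Cl
Why: Vilsmeier-type deoxychlorination of a β-keto ester: the keto or enol oxygen adds to the chloroiminium salt and chloride displaces the activated oxygen by addition–elimination at the β-carbon. The geometry formed is not critical for what follows.

Step 6
Reactants: 10 methyl (Z)-3-chloro-2-methoxy-3-(6-methyl-2-oxo-2H-pyran-5-yl)prop-2-enoate; 11 isoscopoletin (6-hydroxy-7-methoxy-2H-chromen-2-one)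
Product: 12 methyl (Z)-2-methoxy-3-[(7-methoxy-2-oxo-2H-chromen-6-yl)oxy]-3-(6-methyl-2-oxo-2H-pyran-5-yl)prop-2-enoate
Conditions: Cs2CO3, DMF, 50 °C
Reagents that add atoms: none
Why: Nucleophilic vinylic substitution by addition–elimination: the phenoxide of 11 adds to the β-carbon of the β-chloroacrylate and chloride leaves from the ester enolate, as in the classical synthesis of β-aryloxyacrylates from β-chloroacrylates. Carbonate is too weak to deprotonate the pyranone methyl, and phenoxide addition to the lactones is reversible.

Step 7
Reactants: 12 methyl (Z)-2-methoxy-3-[(7-methoxy-2-oxo-2H-chromen-6-yl)oxy]-3-(6-methyl-2-oxo-2H-pyran-5-yl)prop-2-enoate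
Product: 15 7-hydroxy-6-methoxy-5-[(7-methoxy-2-oxo-2H-chromen-6-yl)oxy]-2H-chromen-2-one, via lithium trienolate 13 (not isolated), via dienone 14 (not isolated)
Conditions: LiN(SiMe3)2 (3 equiv), THF (dilute), −78 °C → 0 °C; then 1 M HCl
Reagents that add atoms: none
Why: Proposed new method: LiN(SiMe3)2 removes a proton from the C6 methyl of the pyranone, which is acidified vinylogously by the lactone carbonyl and, through the C5 side chain, by the acrylate ester, to give trienolate 13. The terminal carbon of 13 attacks the ester carbonyl held cis to it and forms C7'–C8'; loss of lithium methoxide gives dienone 14, which is deprotonated at once to the aromatic 7'-phenoxide, and this irreversible aromatization drives the condensation as the final deprotonation drives a Dieckmann reaction. The closest known reaction types are the lateral deprotonation of 6-methyl-2-pyranones for reaction with external electrophiles, the intramolecular Claisen benzannulation of ortho-methyl aryl and heteroaryl esters, and orsellinate-type Claisen cyclizations; ring closure onto a pyranone that leaves the lactone intact has not been shown. Ring B closes in a 6-(enolendo)-exo-trig mode, which is stereoelectronically favoured. No stereocenter is formed. The step needs the ester and the pyranone cis across C5'=C6'; because the charge of 13 is shared with the acrylate, that bond has partial single-bond character, the E and Z isomers interconvert, and only the cis form can close. It also needs the base to spare both lactone carbonyls, which the hindered, non-nucleophilic silylamide secures. Excess base keeps the product as its phenoxide, and the acidic work-up recloses any lactone opened reversibly by the methoxide set free.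

Step 8
Reactants: 15 7-hydroxy-6-methoxy-5-[(7-methoxy-2-oxo-2H-chromen-6-yl)oxy]-2H-chromen-2-one
Product: 16 6,7-dihydroxy-5-[(7-hydroxy-2-oxo-2H-chromen-6-yl)oxy]-2H-chromen-2-one
Conditions: BBr3 (excess), CH2Cl2, −78 °C → rt; then H2O
Reagents that add atoms: none
Why: Lewis-acid cleavage of aryl methyl ethers by BBr3, with bromide attacking the methyl carbon. The diaryl ether offers no alkyl carbon for this attack and the coumarin lactones survive, as in the standard demethylation of methoxycoumarins; water hydrolyses the borate esters.

**Compound list**

1 | tert-butyl acetoacetate (tert-butyl 3-oxobutanoate) | CC(=O)CC(=O)OC(C)(C)C | starting material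
2 | ethyl propiolate | CCOC(=O)C#C | starting material
3 | 1-tert-butyl 5-ethyl (Z)-2-acetylpent-3-enedioate (racemic; Z isomer shown, E and Z interconvert) | CCOC(=O)/C=C\C(C(C)=O)C(=O)OC(C)(C)C | intermediate
4 | tert-butyl 6-methyl-2-oxo-2H-pyran-5-carboxylate | Cc1oc(=O)ccc1C(=O)OC(C)(C)C | intermediate
5 | 6-methyl-2-oxo-2H-pyran-5-carboxylic acid | Cc1oc(=O)ccc1C(=O)O | intermediate
6 | 6-methyl-2-oxo-2H-pyran-5-carbonyl chloride | Cc1oc(=O)ccc1C(Cl)=O | intermediate
7 | methyl methoxyacetate | COCC(=O)OC | starting material
8 | lithium 1,2-dimethoxyethen-1-olate (enolate of 7; double-bond geometry not defined) | [Li+].COC=C([O-])OC | intermediate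
9 | methyl 2-methoxy-3-(6-methyl-2-oxo-2H-pyran-5-yl)-3-oxopropanoate (racemic) | COC(=O)C(OC)C(=O)c1ccc(=O)oc1C | intermediate
10 | methyl (Z)-3-chloro-2-methoxy-3-(6-methyl-2-oxo-2H-pyran-5-yl)prop-2-enoate | COC(=O)/C(OC)=C(\c1ccc(=O)oc1C)Cl | intermediate
11 | isoscopoletin (6-hydroxy-7-methoxy-2H-chromen-2-one) | COc1cc2oc(=O)ccc2cc1O | starting material
12 | methyl (Z)-2-methoxy-3-[(7-methoxy-2-oxo-2H-chromen-6-yl)oxy]-3-(6-methyl-2-oxo-2H-pyran-5-yl)prop-2-enoate | COC(=O)/C(OC)=C(\c1ccc(=O)oc1C)Oc1cc2ccc(=O)oc2cc1OC | intermediate
13 | lithium trienolate of 12 (deprotonated at the pyranone methyl; drawn as the lactone enolate) | [Li+].C=C1OC([O-])=CC=C1/C(Oc1cc2ccc(=O)oc2cc1OC)=C(/OC)C(=O)OC | intermediate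
14 | 6-methoxy-5-[(7-methoxy-2-oxo-2H-chromen-6-yl)oxy]-2H-chromene-2,7(8H)-dione | O=C1C=CC2=C(O1)CC(=O)C(OC)=C2Oc1cc2ccc(=O)oc2cc1OC | intermediate
15 | 7-hydroxy-6-methoxy-5-[(7-methoxy-2-oxo-2H-chromen-6-yl)oxy]-2H-chromen-2-one | O=c1ccc2c(Oc3cc4ccc(=O)oc4cc3OC)c(OC)c(O)cc2o1 | intermediate
16 | 6,7-dihydroxy-5-[(7-hydroxy-2-oxo-2H-chromen-6-yl)oxy]-2H-chromen-2-one | O=c1ccc2cc(Oc3c(O)c(O)cc4oc(=O)ccc34)c(O)cc2o1 | target

**Step count and risks**

Total: 8 steps. Longest linear sequence: 8 steps (1 and 2 to 16); 11 enters at step 6.

Step 7 (key step). The closure may be sluggish, because the charge of 13 is delocalized into the ester it has to attack. The anion could then add intermolecularly to a coumarin C4, or the methoxide set free could open the lactones or displace the aryloxy group by addition–elimination at C5'. The fallback uses known chemistry, sets out from 11 and rejoins the route at 16: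
- Iodination of 11 with N-iodosuccinimide (MeCN, cat. CF3CO2H), directed ortho to the free 6-hydroxyl, should give 6-hydroxy-5-iodo-7-methoxy-2H-chromen-2-one F1.
- Methylation (MeI, K2CO3, acetone) gives 5-iodo-6,7-dimethoxy-2H-chromen-2-one F2.
- Ullmann diaryl ether coupling of F2 with a second portion of 11 (CuI, picolinic acid, K3PO4, DMSO, 90 °C) gives 6,7-dimethoxy-5-[(7-methoxy-2-oxo-2H-chromen-6-yl)oxy]-2H-chromen-2-one F3, the same compound as A4.
- BBr3 under the conditions of step 8 removes its three methyl groups to give 16.

This detour is shorter, but it depends on a doubly ortho-substituted coupling and on the site of iodination.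

Step 6. Addition of the phenoxide may be slow, because the double bond is tetrasubstituted and the α-methoxy group pushes electron density toward the β-carbon. Prolonged heating with base could then start deprotonation of the pyranone methyl and premature cyclization of 10. The fallback sets out from 9 and returns at 12: O-triflation (Tf2O, iPr2NEt, CH2Cl2, −78 °C) gives methyl (Z)-2-methoxy-3-(6-methyl-2-oxo-2H-pyran-5-yl)-3-{[(trifluoromethyl)sulfonyl]oxy}prop-2-enoate F4. F4 is then coupled with 11 under zerovalent palladium catalysis (Pd2(dba)3, 2-(di-tert-butylphosphino)biphenyl, K3PO4, toluene, 80 °C). This replaces conjugate addition by oxidative addition and C–O reductive elimination.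

Step 4. The ester enolate may add to the pyranone ring (at C6 or C2, with ring opening) or deprotonate the C6 methyl of 6 instead of attacking the acid chloride. The fallback sets out from 5 and returns at 9:
- 1,1'-Carbonyldiimidazole converts 5 into (1H-imidazol-1-yl)(6-methyl-2-oxo-2H-pyran-5-yl)methanone F5.
- The magnesium enolate of the malonate half-ester (KO2CCH2CO2Me, MgCl2, Et3N, MeCN) acylates and decarboxylates to methyl 3-(6-methyl-2-oxo-2H-pyran-5-yl)-3-oxopropanoate F6.
- Diazo transfer (4-acetamidobenzenesulfonyl azide, Et3N) gives methyl 2-diazo-3-(6-methyl-2-oxo-2H-pyran-5-yl)-3-oxopropanoate F7.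
- Carbenoid O–H insertion into methanol (Rh2(OAc)4, MeOH, CH2Cl2) gives 9.

No strong base or hard carbanion meets the pyranone on this path.

Step 5. The α-methoxy-β-keto ester enolizes poorly, so activation by the chloroiminium salt may be slow, and formylation at carbon or at the pyranone methyl may compete. The fallback sets out from 9 and returns at 12: O-sulfonylation of the enolate (TsCl, N-methylimidazole, Et3N, MeCN) gives methyl (Z)-2-methoxy-3-(6-methyl-2-oxo-2H-pyran-5-yl)-3-(tosyloxy)prop-2-enoate F8. F8 then undergoes the addition–elimination of step 6 with 11 (Cs2CO3, DMF). A tosylate is much less prone than a triflate to attack at sulfur.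

**Further compounds**

F1 | step 7 | 6-hydroxy-5-iodo-7-methoxy-2H-chromen-2-one | COc1cc2oc(=O)ccc2c(I)c1O
F2 | step 7 | 5-iodo-6,7-dimethoxy-2H-chromen-2-one | COc1cc2oc(=O)ccc2c(I)c1OC
F3 | step 7 | 6,7-dimethoxy-5-[(7-methoxy-2-oxo-2H-chromen-6-yl)oxy]-2H-chromen-2-one | COc1cc2oc(=O)ccc2cc1Oc1c(OC)c(OC)cc2oc(=O)ccc12
F4 | step 6 | methyl (Z)-2-methoxy-3-(6-methyl-2-oxo-2H-pyran-5-yl)-3-{[(trifluoromethyl)sulfonyl]oxy}prop-2-enoate | COC(=O)/C(OC)=C(\c1ccc(=O)oc1C)OS(=O)(=O)C(F)(F)F
F5 | step 4 | (1H-imidazol-1-yl)(6-methyl-2-oxo-2H-pyran-5-yl)methanone | Cc1oc(=O)ccc1C(=O)n1ccnc1
F6 | step 4 | methyl 3-(6-methyl-2-oxo-2H-pyran-5-yl)-3-oxopropanoate | COC(=O)CC(=O)c1ccc(=O)oc1C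
F7 | step 4 | methyl 2-diazo-3-(6-methyl-2-oxo-2H-pyran-5-yl)-3-oxopropanoate | COC(=O)C(=[N+]=[N-])C(=O)c1ccc(=O)oc1C
F8 | step 5 | methyl (Z)-2-methoxy-3-(6-methyl-2-oxo-2H-pyran-5-yl)-3-(tosyloxy)prop-2-enoate | COC(=O)/C(OC)=C(\c1ccc(=O)oc1C)OS(=O)(=O)c1ccc(C)cc1
A1 | alternative 1 | 5,6-dimethoxy-4-[(6-methoxy-1-oxo-2,3-dihydro-1H-inden-5-yl)oxy]-2,3-dihydro-1H-inden-1-one | COc1cc2C(=O)CCc2cc1Oc1c(OC)c(OC)cc2C(=O)CCc12
A2 | alternative 1 | 6,7-dimethoxy-5-[(7-methoxy-2-oxo-3,4-dihydro-2H-chromen-6-yl)oxy]-3,4-dihydro-2H-chromen-2-one | COc1cc2OC(=O)CCc2cc1Oc1c(OC)c(OC)cc2OC(=O)CCc12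
A3 | alternative 2 | (E)-3-{3-[6-((E)-2-carboxyethenyl)-2,3-dimethoxyphenoxy]-4-methoxyphenyl}prop-2-enoic acid | COc1ccc(/C=C/C(=O)O)cc1Oc1c(OC)c(OC)ccc1/C=C/C(=O)O
A4 | alternative 2 | 6,7-dimethoxy-5-[(7-methoxy-2-oxo-2H-chromen-6-yl)oxy]-2H-chromen-2-one | COc1cc2oc(=O)ccc2cc1Oc1c(OC)c(OC)cc2oc(=O)ccc12
A5 | alternative 3 | 6,7-dimethoxy-5-{[4-methoxy-2,4-bis(trimethylsilyloxy)buta-1,3-dien-1-yl]oxy}-2H-chromen-2-one (double-bond geometry not defined) | COC(O[Si](C)(C)C)=CC(O[Si](C)(C)C)=COc1c(OC)c(OC)cc2oc(=O)ccc12
A6 | alternative 3 | methyl propiolate | COC(=O)C#C
A7 | alternative 3 | methyl 5-[(6,7-dimethoxy-2-oxo-2H-chromen-5-yl)oxy]-2,4-dihydroxybenzoate | COC(=O)c1cc(Oc2c(OC)c(OC)cc3oc(=O)ccc23)c(O)cc1O
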